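## The problem

Compound 13 is a (2S)-flavanone: a 7,8-dimethoxylated benzo ring A fused to the dihydropyranone ring C, with ring B, a 3-hydroxy-4,5-dimethoxyphenyl group, on C2. The skeleton is simple; the difficulty is the single stereocentre C2, which is benzylic, bonded to the ring oxygen O1 and β to the C4 ketone. No other centre exists to direct its formation, so a chiral catalyst has to set it. Once the ketone is present, base or strong acid can open ring C by retro-oxa-Michael reaction and re-closure returns racemic material. The route therefore has to keep the ketone masked, or the medium close to neutral, from the moment C2 exists. The free 3′-phenol would compete in any step that uses an oxygen nucleophile or an electrophilic silicon reagent, so it needs a mask that comes off without base. Ring A, with its three contiguous oxygen substituents and the carbonyl carbon, is commercially available as acetophenone 7 and should not be rebuilt. The enabling feature is the C3–C4 bond of ring C: C3 adjoins the ether carbon C2 and C4 is the aryl ketone carbon, so C2–C3 maps onto the alkene of a 1-arylallyl aryl ether and C4 onto a ketone-derived silyl enol ether, two alkenes that a ruthenium carbene can join.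

## Retrosynthesis

**Unmasking (13 from 11).** The first cut is of two O–Si bonds. Target 13 is traced, through the silyl-protected flavanone 12, to the 4-silyloxy-2H-chromene 11, which holds the C4 ketone as an enol silane and the 3′-phenol as a triisopropylsilyl ether. Ending here, and not on a skeletal bond formation at the ketone oxidation level, means the flavanone appears only in the last flask; the enol silane cannot undergo the ring opening that threatens C2. Compound 11 is no simpler in skeleton; the gain is stability. The forward step must protonate C3 and free the phenol without letting an enolate or a basic medium persist.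

**Ring C (11 from 10).** The C3=C4 double bond of 11 is cut, opening ring C to the acyclic diene 10, an (S)-1-arylallyl aryl ether with a 1-(silyloxy)vinyl group ortho to the ether oxygen. The neighbouring cuts are weaker:
- O1–C2 would need an enantioselective oxa-Michael closure, which is reversible and poorly controlled for unactivated substrates.
- C4–C4a would need a Friedel–Crafts acylation under acid strong enough to ionise the C2–O1 bond.
- O1–C8a would need a halogenated ring A and a separate operation for the stereocentre.

The C3=C4 cut leaves all four bonds at C2 in place and turns the two ring carbons into alkenes that are each one step from a common functional group. The forward reaction must start at the vinyl group, accept the electron-rich 1,1-disubstituted enol silane, and not move the double bond into the C2–C3 position.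

**Enol silane (10 from 9).** The enol O–Si bond is cut to give methyl ketone 9. The acetyl group has one enolisable position, so there is no regiochemical question, and 9 is a stable compound that can be purified and stored. Carrying the enol silane through the preceding etherification is ruled out by its lability to alkoxide. The forward step must not ionise the allylic, benzylic C2–O1 bond.

**Ether bond and stereocentre (9 from 6 and 7).** The C2–O1 bond is cut, dividing 9 into the (E)-cinnamyl methyl carbonate 6 and acetophenone 7, used as its sodium aryloxide 8. Making this bond by SN2 displacement at a preformed carbinol would need an extra stereo-defining step and risks ionisation. Cuts at C2–aryl or C2–vinyl offer no established handle for asymmetric induction. Iridium-catalysed allylic etherification forms the bond and the stereocentre together from an achiral linear carbonate, and 7 is bought with every ring A substituent in place. The forward reaction must bring a 2,6-disubstituted, ketone-chelated aryloxide to the benzylic allyl terminus with high facial selectivity and be stopped before the product re-ionises.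

**Ring B side chain (6 from 1 and 3).** The carbonate C–O bond is cut to alcohol 5, 5 is traced by reduction to ester 4, and the C=C bond of 4 is cut to aldehyde 2 and phosphonate 3; the O–Si bond of 2 leads to the commercial phenol 1. Olefination fixes the (E) geometry that the iridium catalyst requires. The phenol is masked as the triisopropylsilyl ether, not the tert-butyldimethylsilyl ether, because step 5 releases methoxide.

## Roads not taken

**Alternative 1:** This road cuts C4a–C4, C4–C3 and O1–C2 together, taking ring C back to 6-iodo-2,3-dimethoxyphenol A1, the aryl alkyne A2 (1-benzyloxy-5-ethynyl-2,3-dimethoxybenzene) and carbon monoxide. Forward, PdCl2(PPh3)2 under CO in diethylamine would couple A1 and A2 to an alkynone, and the amine would promote 6-endo closure to flavone A3.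
- Merits: three bonds and a ring in one flask, two fragments of similar size, and no stereocentre or base-sensitive ketone to protect on the way. It reaches the bicyclic skeleton in fewer steps than the chosen plan.
- Weak points: A3 is flat. C2 would have to be created afterwards by enantioselective 1,4-reduction of a 2-arylchromone, a vinylogous ester with a fully substituted β-carbon. Such reductions are less general than allylic substitution, tend to over-reduce to the flavan-4-ol, and release the flavanone into a hydridic, often basic medium in which ring C can open. 5-Exo closure to the aurone competes in the annulation, and the benzyl ether would have to be hydrogenolysed next to the benzylic C2–O1 bond.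
- Comparison: in convergence and step count this road is better. The chosen plan sets against that a stereocentre made early by a catalytic reaction with a well-understood stereochemical model, and a sequence that is neutral or buffered from then on.

**Alternative 2:** This road makes ring A instead of ring C: the C8a–C4a bond is cut and the arene is traced to dimethyl squarate A4. An (E)-alkenyl lithium reagent carrying the ketal-masked C4 and the (R)-silyloxy carbinol would add to A4 to give the 4-alkenyl-4-hydroxycyclobutenone A5. Heating A5 opens it to a dienylketene, and 6π electrocyclisation and tautomerisation give hydroquinone A6.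
- Merits: a thermal, reagent-free arene construction with unambiguous substituent placement, and a carbinol stereocentre that can be made by well-tried carbonyl chemistry and later closed onto the C8a phenol with inversion. It would be the better road for analogues with varied ring A substitution, and it needs no transition metal for ring formation.
- Weak points: it builds the one part of 13 that can be bought as 7. A6 carries a hydroxyl at C6 that 13 lacks, so the two phenols must be told apart and one removed through its triflate. The ketal must be cleaved, ring C closed by a Mitsunobu reaction at an electron-rich benzylic carbinol (ionisation and loss of configuration are possible), and the benzyl ether removed.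
- Comparison: for 13 itself the chosen plan is much shorter and has no deoxygenation to perform.

**Alternative 3:** This road cuts O1–C8a. The (1R,3S)-bromo diol A7 would be closed with Pd(OAc)2, a bulky di-tert-butylbiarylphosphine and Cs2CO3 to the (2S,4R)-flavan-4-ol A8; oxidation of the C4 hydroxyl and hydrogenolysis of the benzyl ether would follow.
- Merits: no bond to C2 is touched during ring closure and no alkene is present, so C2 is safer than in a metathesis, where it is allylic and exposed to double-bond migration. Carbonate base is harmless at the alcohol oxidation level. On this point the road is better than the chosen one.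
- Weak points: the bromide of A7 sits between a methoxy group and the branched side chain, so oxidative addition to zerovalent palladium and C–O reductive elimination from a crowded aryl palladium alkoxide are slow. A secondary benzylic alkoxide on palladium can undergo β-hydride elimination to a ketone and the reduced arene, and the C4 hydroxyl can bind the metal and be oxidised the same way. The C4 stereocentre is made with care and then destroyed. A7 needs a brominated ring A aldehyde and a stereoselective chain assembly, and two steps follow the key step.
- Comparison: the chosen plan sets against the safer C2 a shorter sequence, a single stereocentre made once, a commercial ring A piece, and a ring closure indifferent to ortho substitution. Migration in the metathesis is addressed by additive, temperature and reaction time.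

Key step: step 7

Assumption: with the cyclometalated iridium catalyst from the (Sa,Sc,Sc) phosphoramidite, the aryloxide is taken to add to the face of the cinnamyl terminus that gives the (S) ether, as the usual model for this ligand family predicts; should the sense prove opposite, the (Ra,Rc,Rc) antipode is used and nothing else changes.

Ligand L in step 5 is (Sa,Sc,Sc)-O,O′-(1,1′-binaphthalene-2,2′-diyl) N,N-bis(1-phenylethyl)phosphoramidite.

## Route

Step 1
Reactants: 1 3-hydroxy-4,5-dimethoxybenzaldehyde
Product: 2 3,4-dimethoxy-5-(triisopropylsilyloxy)benzaldehyde
Conditions: TIPSCl, imidazole, DMF, rt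
Reagents that add atoms: triisopropylsilyl chloride, CC(C)[Si](Cl)(C(C)C)C(C)C
Why: Silylation of a phenol with a trialkylsilyl chloride and imidazole; the triisopropylsilyl ether is chosen because it should withstand the sodium methoxide released in step 5, and the aldehyde is not affected.

Step 2
Reactants: 2 3,4-dimethoxy-5-(triisopropylsilyloxy)benzaldehyde; 3 triethyl phosphonoacetate
Product: 4 ethyl (E)-3-[3,4-dimethoxy-5-(triisopropylsilyloxy)phenyl]prop-2-enoate
Conditions: LiCl, DBU, MeCN, rt
Reagents that add atoms: none
Why: Horner–Wadsworth–Emmons olefination under Masamune–Roush conditions; a stabilised phosphonate and a non-enolisable aromatic aldehyde should give the (E)-cinnamate, and the amine base leaves the aryl silyl ether alone.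

Step 3
Reactants: 4 ethyl (E)-3-[3,4-dimethoxy-5-(triisopropylsilyloxy)phenyl]prop-2-enoate
Product: 5 (E)-3-[3,4-dimethoxy-5-(triisopropylsilyloxy)phenyl]prop-2-en-1-ol
Conditions: i-Bu2AlH (2.5 equiv), CH2Cl2, −78 °C; aq. potassium sodium tartrate (KNaC4H4O6)
Reagents that add atoms: none
Why: 1,2-Reduction of an α,β-unsaturated ester by i-Bu2AlH at low temperature gives the allylic alcohol without touching the alkene or the silyl ether.

Step 4
Reactants: 5 (E)-3-[3,4-dimethoxy-5-(triisopropylsilyloxy)phenyl]prop-2-en-1-ol
Product: 6 (E)-3-[3,4-dimethoxy-5-(triisopropylsilyloxy)phenyl]prop-2-enyl methyl carbonate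
Conditions: ClCO2Me, pyridine, CH2Cl2, 0 °C
Reagents that add atoms: methyl chloroformate, COC(=O)Cl
Why: Acylation of a primary allylic alcohol with a chloroformate; the methyl carbonate is the usual leaving group for iridium-catalysed allylic substitution because ionisation is followed by loss of CO2.

Step 5
Reactants: 6 (E)-3-[3,4-dimethoxy-5-(triisopropylsilyloxy)phenyl]prop-2-enyl methyl carbonate; 7 1-(2-hydroxy-3,4-dimethoxyphenyl)ethanone
Product: 9 1-(2-{(1S)-1-[3,4-dimethoxy-5-(triisopropylsilyloxy)phenyl]prop-2-enyloxy}-3,4-dimethoxyphenyl)ethanone, via sodium 6-acetyl-2,3-dimethoxyphenolate 8 (not isolated)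
Conditions: [Ir(cod)Cl]2 (2 mol%), L (4 mol%), n-PrNH2, THF, 50 °C, then evaporation; 7 (1.5 equiv), NaH (1.5 equiv), THF, 0 °C; then 6, THF, rt
Reagents that add atoms: none
Why: Iridium-catalysed asymmetric allylic etherification of a linear cinnamyl carbonate with an alkali aryloxide: the cyclometalated iridium–phosphoramidite complex ionises 6 to a π-allyl species and aryloxide 8 attacks the aryl-substituted terminus anti to the metal, so the branched ether forms and the ligand fixes the face, giving the (S) centre that becomes C2. The electron-rich aryl group favours attack at the benzylic terminus, and the reaction is to be stopped at full consumption of 6 so that the product does not re-ionise.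

Step 6
Reactants: 9 1-(2-{(1S)-1-[3,4-dimethoxy-5-(triisopropylsilyloxy)phenyl]prop-2-enyloxy}-3,4-dimethoxyphenyl)ethanone
Product: 10 1-[1-(tert-butyldimethylsilyloxy)ethenyl]-2-{(1S)-1-[3,4-dimethoxy-5-(triisopropylsilyloxy)phenyl]prop-2-enyloxy}-3,4-dimethoxybenzene
Conditions: TBSOTf (1.2 equiv), Et3N (2.5 equiv), CH2Cl2, −78 → 0 °C
Reagents that add atoms: tert-butyldimethylsilyl trifluoromethanesulfonate, CC(C)(C)[Si](C)(C)OS(=O)(=O)C(F)(F)F
Why: Soft enolisation of an aryl methyl ketone with a silyl triflate and a tertiary amine gives the terminal silyl enol ether, the acetyl group having one enolisable position; excess Et3N keeps the medium free of acid so that the ionisable allyl aryl ether and its stereocentre are not disturbed.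

Step 7
Reactants: 10 1-[1-(tert-butyldimethylsilyloxy)ethenyl]-2-{(1S)-1-[3,4-dimethoxy-5-(triisopropylsilyloxy)phenyl]prop-2-enyloxy}-3,4-dimethoxybenzene
Product: 11 (2S)-4-(tert-butyldimethylsilyloxy)-2-[3,4-dimethoxy-5-(triisopropylsilyloxy)phenyl]-7,8-dimethoxy-2H-chromene
Conditions: RuCl2(=CHPh)(H2IMes)(PCy3) (second-generation Grubbs catalyst, 5 mol%), 1,4-benzoquinone (10 mol%), degassed toluene (0.01 M), 50 °C
Reagents that add atoms: none
Why: Ring-closing olefin metathesis through ruthenacyclobutane intermediates: the ruthenium benzylidene exchanges onto the monosubstituted allyl ether alkene of 10, the resulting alkylidene adds across the 1,1-disubstituted silyl enol ether in an intramolecular [2+2] cycloaddition, and cycloreversion gives the C3=C4 bond of 11 and a ruthenium methylidene that re-enters at the vinyl group of the next molecule with release of ethylene. The closest known reaction types are the ring-closing metathesis of olefinic silyl enol ethers to cyclic enol silanes, including 4-silyloxy-1,2-dihydroquinolines from the nitrogen analogues of 10, and that of 2-vinylaryl allyl ethers to 2H-chromenes. Ring C closes as an unstrained six-membered ring because the two alkenes are held on adjacent positions of ring A through O1 and C4a, so cyclisation at 0.01 M should outrun cross-metathesis. No stereocentre is formed, and C2, set in step 5, is a spectator because none of its bonds takes part. The step needs initiation at the vinyl group and not at the enol silane, which the lower substitution and lower electron density of the vinyl group should secure. It also needs the double bond to stay out of the C2–C3 position, for which 1,4-benzoquinone (to intercept ruthenium hydrides), a moderate temperature and a short reaction time are provided. The product is the enol silane of the flavanone, a form in which the ketone cannot trigger retro-oxa-Michael opening.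

Step 8
Reactants: 11 (2S)-4-(tert-butyldimethylsilyloxy)-2-[3,4-dimethoxy-5-(triisopropylsilyloxy)phenyl]-7,8-dimethoxy-2H-chromene
Product: 13 (2S)-2-(3-hydroxy-4,5-dimethoxyphenyl)-7,8-dimethoxy-2,3-dihydro-4H-chromen-4-one, via silyl-protected flavanone 12 (not isolated)
Conditions: TBAF (2.5 equiv), AcOH (3 equiv), THF, 0 °C → rt
Reagents that add atoms: none
Why: Fluoride-mediated desilylation: the less hindered tert-butyldimethylsilyl enol ether should go first, with protonation at C3 by AcOH to give 12, and the aryl triisopropylsilyl ether second. The acetic acid buffer keeps the medium from turning basic, so ring C should not open by E1cB loss of the aryloxide and C2 keeps its configuration; C3 becomes a methylene, so no new stereocentre arises.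

## Compound list

1 | 3-hydroxy-4,5-dimethoxybenzaldehyde | COc1cc(C=O)cc(O)c1OC | starting material
2 | 3,4-dimethoxy-5-(triisopropylsilyloxy)benzaldehyde | COc1cc(C=O)cc(O[Si](C(C)C)(C(C)C)C(C)C)c1OC | intermediate
3 | triethyl phosphonoacetate | CCOC(=O)CP(=O)(OCC)OCC | starting material
4 | ethyl (E)-3-[3,4-dimethoxy-5-(triisopropylsilyloxy)phenyl]prop-2-enoate | CCOC(=O)/C=C/c1cc(OC)c(OC)c(O[Si](C(C)C)(C(C)C)C(C)C)c1 | intermediate
5 | (E)-3-[3,4-dimethoxy-5-(triisopropylsilyloxy)phenyl]prop-2-en-1-ol | OC/C=C/c1cc(OC)c(OC)c(O[Si](C(C)C)(C(C)C)C(C)C)c1 | intermediate
6 | (E)-3-[3,4-dimethoxy-5-(triisopropylsilyloxy)phenyl]prop-2-enyl methyl carbonate | COC(=O)OC/C=C/c1cc(OC)c(OC)c(O[Si](C(C)C)(C(C)C)C(C)C)c1 | intermediate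
7 | 1-(2-hydroxy-3,4-dimethoxyphenyl)ethanone (2′-hydroxy-3′,4′-dimethoxyacetophenone) | CC(=O)c1ccc(OC)c(OC)c1O | starting material
8 | sodium 6-acetyl-2,3-dimethoxyphenolate | CC(=O)c1ccc(OC)c(OC)c1[O-].[Na+] | intermediate
9 | 1-(2-{(1S)-1-[3,4-dimethoxy-5-(triisopropylsilyloxy)phenyl]prop-2-enyloxy}-3,4-dimethoxyphenyl)ethanone | CC(=O)c1ccc(OC)c(OC)c1O[C@@H](C=C)c1cc(OC)c(OC)c(O[Si](C(C)C)(C(C)C)C(C)C)c1 | intermediate
10 | 1-[1-(tert-butyldimethylsilyloxy)ethenyl]-2-{(1S)-1-[3,4-dimethoxy-5-(triisopropylsilyloxy)phenyl]prop-2-enyloxy}-3,4-dimethoxybenzene | C=C(O[Si](C)(C)C(C)(C)C)c1ccc(OC)c(OC)c1O[C@@H](C=C)c1cc(OC)c(OC)c(O[Si](C(C)C)(C(C)C)C(C)C)c1 | intermediate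
11 | (2S)-4-(tert-butyldimethylsilyloxy)-2-[3,4-dimethoxy-5-(triisopropylsilyloxy)phenyl]-7,8-dimethoxy-2H-chromene | COc1cc([C@@H]2C=C(O[Si](C)(C)C(C)(C)C)c3ccc(OC)c(OC)c3O2)cc(O[Si](C(C)C)(C(C)C)C(C)C)c1OC | intermediate
12 | (2S)-2-[3,4-dimethoxy-5-(triisopropylsilyloxy)phenyl]-7,8-dimethoxy-2,3-dihydro-4H-chromen-4-one | COc1cc([C@@H]2CC(=O)c3ccc(OC)c(OC)c3O2)cc(O[Si](C(C)C)(C(C)C)C(C)C)c1OC | intermediate
13 | (2S)-2-(3-hydroxy-4,5-dimethoxyphenyl)-7,8-dimethoxy-2,3-dihydro-4H-chromen-4-one | COc1cc([C@@H]2CC(=O)c3ccc(OC)c(OC)c3O2)cc(O)c1OC | target

## Step count and risks

Total: 8 steps. Longest linear sequence: 8 steps (1 → 13); acetophenone 7 enters unchanged in step 5.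

**Step 7 (key step).**
- What may go wrong: migration of a double bond under ruthenium hydride catalysis, either of the allyl ether alkene into conjugation before closure or of C3=C4 into C2=C3 after it, which would erase C2. The ruthenium methylidene may also be captured by the electron-rich enol silane as a poorly active heteroatom-substituted carbene, stalling turnover. Adventitious hydrolysis of the enol silane is harmless, since it gives 12.
- Fallback: it sets out from ketone 9, comes back at 12, and also bypasses step 6. NaBH4 in MeOH reduces 9 to the secondary benzylic alcohol F1 (both carbinol epimers). The Burgess reagent dehydrates F1 to the ortho-vinyl aryl allyl ether F2. The second-generation Grubbs catalyst in CH2Cl2 at 40 °C closes F2, a diene of two monosubstituted alkenes, to the (S)-2H-chromene F3. Mukaiyama hydration (Co(acac)2, PhSiH3, O2) places the hydroxyl at the benzylic C4 to give the flavan-4-ol F4. Dess–Martin periodinane oxidises F4 to 12, which is desilylated as in step 8. The detour costs four extra operations and carries the alkene-migration risk only in its best-precedented form.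

**Step 5.**
- What may go wrong: slow attack by the sodium-chelated, 2,6-disubstituted aryloxide, and re-ionisation of the branched ether by the catalyst once 6 is consumed, which erodes the enantiomeric purity and leaks material to the linear ether. The sense of induction also rests on the assumption stated before the steps.

**Step 8.**
- What may go wrong: opening of ring C by E1cB elimination of the ring A aryloxide from a fluoride-generated enolate, followed by unselective re-closure, that is, racemisation at C2; the risk is highest if the buffer is exhausted while the aryl silyl ether is still being cleaved.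
- Fallback: it sets out from 11 and comes back at 13, separating the two unmaskings so that neither passes through a basic medium. Dilute aqueous HCl in THF at 0 °C hydrolyses the enol silane by C3 protonation to 12, which is isolated. The aryl silyl ether of 12 is then cleaved with the acidic fluoride source Et3N·3HF in MeCN to give 13. No compound outside the compound list is made.

## Further compounds

F1 | step 7 | 1-(2-{(1S)-1-[3,4-dimethoxy-5-(triisopropylsilyloxy)phenyl]prop-2-enyloxy}-3,4-dimethoxyphenyl)ethanol, both carbinol epimers | CC(O)c1ccc(OC)c(OC)c1O[C@@H](C=C)c1cc(OC)c(OC)c(O[Si](C(C)C)(C(C)C)C(C)C)c1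
F2 | step 7 | 1-ethenyl-2-{(1S)-1-[3,4-dimethoxy-5-(triisopropylsilyloxy)phenyl]prop-2-enyloxy}-3,4-dimethoxybenzene | C=Cc1ccc(OC)c(OC)c1O[C@@H](C=C)c1cc(OC)c(OC)c(O[Si](C(C)C)(C(C)C)C(C)C)c1
F3 | step 7 | (2S)-2-[3,4-dimethoxy-5-(triisopropylsilyloxy)phenyl]-7,8-dimethoxy-2H-chromene | COc1cc([C@@H]2C=Cc3ccc(OC)c(OC)c3O2)cc(O[Si](C(C)C)(C(C)C)C(C)C)c1OC
F4 | step 7 | (2S)-2-[3,4-dimethoxy-5-(triisopropylsilyloxy)phenyl]-7,8-dimethoxy-3,4-dihydro-2H-chromen-4-ol, both C4 epimers | COc1cc([C@@H]2CC(O)c3ccc(OC)c(OC)c3O2)cc(O[Si](C(C)C)(C(C)C)C(C)C)c1OC
F0 | step 8 | none | none
A1 | alternative 1 | 6-iodo-2,3-dimethoxyphenol | Oc1c(I)ccc(OC)c1OC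
A2 | alternative 1 | 1-benzyloxy-5-ethynyl-2,3-dimethoxybenzene | C#Cc1cc(OC)c(OC)c(OCc2ccccc2)c1
A3 | alternative 1 | 3′-benzyloxy-4′,5′,7,8-tetramethoxyflavone | COc1cc(-c2cc(=O)c3ccc(OC)c(OC)c3o2)cc(OCc4ccccc4)c1OC
A4 | alternative 2 | dimethyl squarate (3,4-dimethoxycyclobut-3-ene-1,2-dione) | COC1=C(OC)C(=O)C1=O
A5 | alternative 2 | 4-hydroxy-2,3-dimethoxy-4-[(E)-alkenyl]cyclobut-2-enone carrying the ketal-masked (R)-β-silyloxy ketone chain | COC1=C(OC)C(O)(/C=C/C2(C[C@@H](O[Si](C)(C)C(C)(C)C)c3cc(OC)c(OC)c(OCc4ccccc4)c3)OCCO2)C1=O
A6 | alternative 2 | 2,3-dimethoxyhydroquinone carrying the ketal-masked (R)-β-silyloxy ketone chain | Oc1c(OC)c(OC)c(O)cc1C1(C[C@@H](O[Si](C)(C)C(C)(C)C)c2cc(OC)c(OC)c(OCc3ccccc3)c2)OCCO1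
A7 | alternative 3 | (1R,3S)-3-(3-benzyloxy-4,5-dimethoxyphenyl)-1-(2-bromo-3,4-dimethoxyphenyl)propane-1,3-diol | COc1cc([C@@H](O)C[C@@H](O)c2ccc(OC)c(OC)c2Br)cc(OCc2ccccc2)c1OC
A8 | alternative 3 | (2S,4R)-2-(3-benzyloxy-4,5-dimethoxyphenyl)-7,8-dimethoxy-3,4-dihydro-2H-chromen-4-ol | COc1cc([C@@H]2C[C@@H](O)c3ccc(OC)c(OC)c3O2)cc(OCc4ccccc4)c1OC
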